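**Plan**
- Retrosynthesis: the late changes at C3, C15 and C19 are taken back first. The side chain is then cut at C11–C12 (Wittig olefination, then saturation) into a ring-bound C11 aldehyde and a C12–C15 ylide carrying the C16 methyl group. Ring B is cut at C7–C8 and C9–C10 by a Diels–Alder disconnection.
- Enabling feature: ring B holds quaternary C10 next to chain-bearing C9, which is next to methyl-bearing C8. This is the imprint of a but-2-ynoate added across the diene C10=C5–C6=C7 of a ring A 2-methyl-1-vinylcyclohexene.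
- Forward order: ring A is built from 2-methylcyclohexane-1,3-dione (hydroxymethylation gives C19, then desymmetrising reduction, C10 methylation, enol triflate, vinylation). The cycloaddition closes ring B, and the chain is joined last at C11.
- Stereochemistry: C3 and C4 come from a catalyst-controlled ketone reduction, C10 from the diene face left open by O3 and C19, C5 and C9 from hydrogen and proton delivery anti to the C10 methyl group, and C13 from (S)-2-methylbutane-1,4-diol. C3 is inverted at the end through the ketone.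

Key step: step 11

Remark: labdane numbering is used for every compound that contains ring A (C19 = oxygen-bearing carbon on C4, C18 = methyl on C4, C20 = methyl on C10, C17 = methyl on C8); α denotes the ring face on which the C19 arm lies and β the opposite face.

**Route**

Step 1
Reactants: 1 (S)-2-methylbutane-1,4-diol
Product: 2 (S)-4-(tert-butyldimethylsilyloxy)-2-methylbutan-1-ol
Conditions: TBSCl (1.0 equiv), imidazole, CH2Cl2, −40 → 0 °C
Reagents that add atoms: tert-butyldimethylsilyl chloride, CC(C)(C)[Si](C)(C)Cl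
Why: Monosilylation of a diol with a bulky silyl chloride should prefer the C4 hydroxyl, which lies one methylene further from the methyl branch than the C1 hydroxyl, the regioisomer and the bis-ether being removed by chromatography while the stereocentre is untouched.

Step 2
Reactants: 2 (S)-4-(tert-butyldimethylsilyloxy)-2-methylbutan-1-ol
Product: 3 (S)-tert-butyl(4-iodo-3-methylbutoxy)dimethylsilane
Conditions: PPh3, I2, imidazole, CH2Cl2, 0 °C → rt
Reagents that add atoms: iodine, [I][I]
Why: Appel-type iodination (Garegg–Samuelsson conditions) converts the primary alcohol to the iodide by SN2 displacement of the oxyphosphonium group without touching the adjacent stereocentre or the silyl ether.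

Step 3
Reactants: 3 (S)-tert-butyl(4-iodo-3-methylbutoxy)dimethylsilane
Product: 4 [(S)-4-(tert-butyldimethylsilyloxy)-2-methylbutyl]triphenylphosphonium iodide
Conditions: PPh3, i-Pr2NEt (cat.), MeCN, reflux
Reagents that add atoms: triphenylphosphine, c1ccc(cc1)P(c1ccccc1)c1ccccc1
Why: SN2 quaternisation of triphenylphosphine by a β-branched primary iodide is the standard entry to Wittig salts of this kind and only needs prolonged heating.

Step 4
Reactants: 5 2-methylcyclohexane-1,3-dione; 6 formaldehyde
Product: 7 2-(hydroxymethyl)-2-methylcyclohexane-1,3-dione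
Conditions: 37% aq. HCHO, KHCO3 (cat.), H2O, rt
Reagents that add atoms: none
Why: Aldol hydroxymethylation (Tollens-type) of the acidic 2-alkyl-1,3-dione with formaldehyde forms the quaternary carbon that becomes C4 and brings in C19 at the alcohol level.

Step 5
Reactants: 7 2-(hydroxymethyl)-2-methylcyclohexane-1,3-dione
Product: 8 2-[(tert-butyldiphenylsilyloxy)methyl]-2-methylcyclohexane-1,3-dione
Conditions: TBDPSCl, imidazole, DMAP (cat.), CH2Cl2, 0 °C → rt
Reagents that add atoms: tert-butyldiphenylsilyl chloride, CC(C)(C)[Si](Cl)(c1ccccc1)c1ccccc1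
Why: Silylation of the primary alcohol under mildly basic conditions blocks the retro-aldol pathway and installs the bulky, acid-stable group that later differentiates the two faces of ring A.

Step 6
Reactants: 8 2-[(tert-butyldiphenylsilyloxy)methyl]-2-methylcyclohexane-1,3-dione
Product: 9 (2R,3R)-2-[(tert-butyldiphenylsilyloxy)methyl]-3-hydroxy-2-methylcyclohexan-1-one
Conditions: (S)-2-methyl-CBS-oxazaborolidine [(S)-1-methyl-3,3-diphenyltetrahydro-1H,3H-pyrrolo[1,2-c][1,3,2]oxazaborole] (20 mol %), catecholborane, PhNEt2, toluene, −60 °C; then H2O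
Reagents that add atoms: none
Why: Corey–Bakshi–Shibata reduction desymmetrises the dione, the catalyst reading the quaternary flank as large and the methylene flank as small to give the 3R carbinol while hydride enters anti to the bulky silyloxymethyl arm, so that the hydroxyl is cis to that arm and the quaternary carbon (C4) becomes the 2R stereocentre.

Step 7
Reactants: 9 (2R,3R)-2-[(tert-butyldiphenylsilyloxy)methyl]-3-hydroxy-2-methylcyclohexan-1-one
Product: 10 (2R,3R)-3-(tert-butyldimethylsilyloxy)-2-[(tert-butyldiphenylsilyloxy)methyl]-2-methylcyclohexan-1-one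
Conditions: TBSOTf, 2,6-lutidine, CH2Cl2, −78 → 0 °C
Reagents that add atoms: tert-butyldimethylsilyl triflate, CC(C)(C)[Si](C)(C)OS(=O)(=O)C(F)(F)F
Why: Silylation with the silyl triflate is the usual way to protect a hindered secondary alcohol next to a quaternary carbon and removes the retro-aldol risk of the free ketol before strong base is used.

Step 8
Reactants: 10 (2R,3R)-3-(tert-butyldimethylsilyloxy)-2-[(tert-butyldiphenylsilyloxy)methyl]-2-methylcyclohexan-1-one
Product: 12 (2R,3R)-3-(tert-butyldimethylsilyloxy)-2-[(tert-butyldiphenylsilyloxy)methyl]-2,6-dimethylcyclohexan-1-one (both C6 epimers), via lithium enolate 11 (not isolated)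
Conditions: LiN(i-Pr)2, THF, −78 °C; MeI, −78 → −20 °C
Reagents that add atoms: methyl iodide, CI
Why: Enolate alkylation can only take place on the methylene side of the ketone because the other α-carbon is quaternary, and the configuration of the new methyl-bearing carbon (C10) is irrelevant since it becomes trigonal in the next step.

Step 9
Reactants: 12 (2R,3R)-3-(tert-butyldimethylsilyloxy)-2-[(tert-butyldiphenylsilyloxy)methyl]-2,6-dimethylcyclohexan-1-one
Product: 14 (5R,6R)-5-(tert-butyldimethylsilyloxy)-6-[(tert-butyldiphenylsilyloxy)methyl]-2,6-dimethylcyclohex-1-en-1-yl trifluoromethanesulfonate, via potassium enolate 13 (not isolated)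
Conditions: KN(SiMe3)2, THF, −78 → 0 °C; PhNTf2, −78 °C → rt
Reagents that add atoms: N-phenylbis(trifluoromethanesulfonimide), O=S(=O)(N(c1ccccc1)S(=O)(=O)C(F)(F)F)C(F)(F)F
Why: Enol triflate formation from the only possible enolate gives the tetrasubstituted C5=C10 triflate, as is known for 2,2,6-trisubstituted cyclohexanones.

Step 10
Reactants: 14 (5R,6R)-5-(tert-butyldimethylsilyloxy)-6-[(tert-butyldiphenylsilyloxy)methyl]-2,6-dimethylcyclohex-1-en-1-yl trifluoromethanesulfonate
Product: 15 tert-butyl{[(1R,2R)-2-[(tert-butyldiphenylsilyloxy)methyl]-2,4-dimethyl-3-vinylcyclohex-3-en-1-yl]oxy}dimethylsilane (ring A diene, 3α-OTBS, 19-OTBDPS)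
Conditions: CH2=CHSnBu3, Pd(PPh3)4 (5 mol %), LiCl, THF, reflux
Reagents that add atoms: tributyl(vinyl)stannane, CCCC[Sn](CCCC)(CCCC)C=C
Why: Stille coupling of a hindered cyclohexenyl triflate with a vinylstannane under zerovalent palladium catalysis with LiCl is the established route to 2,6,6-trisubstituted 1-vinylcyclohexenes and leaves both silyl ethers intact.

Step 11
Reactants: 15 ring A diene; 16 methyl but-2-ynoate
Product: 17 methyl 3α-(tert-butyldimethylsilyloxy)-19-(tert-butyldiphenylsilyloxy)-12,13,14,15,16-pentanorlabda-5,8-dien-11-oate (C20 α, cis to C19 and O3)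
Conditions: 16 (3 equiv), EtAlCl2 (1.5 equiv), CH2Cl2, −20 °C → rt
Reagents that add atoms: none
Why: The EtAlCl2-complexed ynoate and the diene C10=C5–C6=C7 of 15 combine in a concerted, asynchronous [4+2] cycloaddition that forms C7–C8 and C9–C10 and leaves the C5=C6 and C8=C9 double bonds of a 1,4-cyclohexadiene. The closest known reaction type is the Diels–Alder reaction of 1,3,3-trimethyl-2-vinylcyclohexene with acetylenic esters, which is used to assemble drimane skeletons. Ring B closes as the six-membered cycloaddition ring, annulated onto ring A across C5–C10 in an intermolecular [4+2] mode. The one new stereocentre, quaternary C10, is set by the C3 and C4 centres of the diene: both the C3 silyloxy group and the C19 silyloxymethyl arm lie on the α face, and in the half-chair with O3 equatorial the C19 arm is pseudoaxial there, so C9 should bond from the β face and C20 should end up α, cis to C19. The step needs one orientation and one face: the orientation follows from the larger HOMO coefficient at the unsubstituted terminus C7, which bonds to the electrophilic β-carbon of the ynoate so that the ester-bearing carbon becomes C9, and the face is secured by the two α substituents, acyclic silyl ethers being chosen because they let ring A adopt the half-chair that exposes the β face and because they tolerate the Lewis acid. An alkyne dienophile raises no endo or exo question.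

Step 12
Reactants: 17 bicyclic dienoate
Product: 18 methyl 3α-(tert-butyldimethylsilyloxy)-19-(tert-butyldiphenylsilyloxy)-12,13,14,15,16-pentanorlabd-8-en-11-oate (5β-H, trans-fused)
Conditions: H2 (1 atm), Pd/C (10% palladium on carbon), EtOAc, rt
Reagents that add atoms: none
Why: Heterogeneous hydrogenation reduces only the trisubstituted C5=C6 bond, the tetrasubstituted ester-conjugated C8=C9 bond being inert, and hydrogen is delivered to the β face because the α face of C5 is covered by the axial C20 methyl group and the axial C19 arm, which gives H-5 β and the trans ring fusion.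

Step 13
Reactants: 18 trans-fused enoate
Product: 19 3α-(tert-butyldimethylsilyloxy)-19-(tert-butyldiphenylsilyloxy)-12,13,14,15,16-pentanorlabd-8-en-11-ol
Conditions: i-Bu2AlH (2.5 equiv), CH2Cl2, −78 → 0 °C
Reagents that add atoms: none
Why: Hydride reduction of a conjugated ester with i-Bu2AlH gives the allylic alcohol by 1,2-reduction and does not affect silyl ethers or the tetrasubstituted alkene.

Step 14
Reactants: 19 allylic alcohol
Product: 20 3α-(tert-butyldimethylsilyloxy)-19-(tert-butyldiphenylsilyloxy)-12,13,14,15,16-pentanorlabd-8-en-11-al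
Conditions: Dess–Martin periodinane, NaHCO3, CH2Cl2, rt
Reagents that add atoms: none
Why: Dess–Martin oxidation of the primary allylic alcohol gives the conjugated enal, which has no α-hydrogen and is therefore configurationally safe.

Step 15
Reactants: 20 conjugated enal
Product: 22 3α-(tert-butyldimethylsilyloxy)-19-(tert-butyldiphenylsilyloxy)-12,13,14,15,16-pentanorlabd-7-en-11-al (9β-H, formyl group α and equatorial), via potassium dienolate 21 (not isolated)
Conditions: t-BuOK, t-BuOH/THF, argon, 0 °C → rt; then inverse quench into 10% aq. AcOH, 0 °C; used crude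
Reagents that add atoms: none
Why: Deconjugation through the extended enolate (Ringold–Malhotra type) should work because under equilibrating alkoxide conditions the more substituted endocyclic dienolate (C7=C8, C9=C11) prevails over the exocyclic one from C17, and kinetic protonation at the α-carbon C9 from the β face, anti to the axial C20 methyl group, gives the C7=C8 alkene with H-9 β.

Step 16
Reactants: 22 β,γ-unsaturated aldehyde; 4 phosphonium iodide
Product: 24 (11Z,13S)-3α,15-bis(tert-butyldimethylsilyloxy)-19-(tert-butyldiphenylsilyloxy)labda-7,11-diene, via phosphorus ylide 23 (not isolated)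
Conditions: 4, NaN(SiMe3)2, THF, 0 °C; then 22, −78 °C → rt
Reagents that add atoms: none
Why: Wittig olefination with a non-stabilised ylide forms C11=C12 (Z expected, the geometry being erased in the next step), fast addition at −78 °C should outrun enolisation of the α-branched aldehyde, and C13 arrives unchanged from the diol.

Step 17
Reactants: 24 labda-7,11-diene
Product: 25 (13R)-3α,15-bis(tert-butyldimethylsilyloxy)-19-(tert-butyldiphenylsilyloxy)labd-7-ene
Conditions: TsNHNH2, NaOAc, DME/H2O, reflux
Reagents that add atoms: none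
Why: Diimide reduction is selective for the 1,2-disubstituted C11=C12 alkene over the trisubstituted C7=C8 alkene and cannot shift double bonds.

Step 18
Reactants: 25 tris-silyl ether
Product: 26 (13R)-19-(tert-butyldiphenylsilyloxy)labd-7-ene-3α,15-diol
Conditions: HCl (1.25 M in MeOH), MeOH/CH2Cl2, 0 °C → rt
Reagents that add atoms: none
Why: Acid-catalysed methanolysis removes the primary and the secondary tert-butyldimethylsilyl ether while the far more acid-stable tert-butyldiphenylsilyl ether at C19 stays in place.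

Step 19
Reactants: 26 3α,15-diol
Product: 27 (13R)-19-(tert-butyldiphenylsilyloxy)-3-oxolabd-7-en-15-oic acid
Conditions: CrO3, H2SO4, acetone, 0 °C
Reagents that add atoms: water, O
Why: Jones oxidation converts the primary C15 alcohol to the acid through the aldehyde hydrate and the C3 alcohol to the ketone in one operation, the silyl ether and the trisubstituted alkene tolerating the brief treatment at 0 °C and no stereocentre next to the new ketone being epimerisable.

Step 20
Reactants: 27 keto acid
Product: 28 (13R)-19-(tert-butyldiphenylsilyloxy)-3β-hydroxylabd-7-en-15-oic acid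
Conditions: LiBH(s-Bu)3 (3 equiv), THF, −78 °C; then 1 M HCl
Reagents that add atoms: none
Why: Reduction with the bulky borohydride takes the equatorial trajectory from the α side, avoiding the syn-axial hydrogens at C1 and C5 on the β face, and so gives the axial 3β-alcohol with the configuration of the target, the first equivalent only deprotonating the acid, whose carboxylate is not reduced.

Step 21
Reactants: 28 3β-hydroxy acid
Product: 30 (13R)-3β-acetoxy-19-(tert-butyldiphenylsilyloxy)labd-7-en-15-oic acid, via mixed acetic anhydride 29 (not isolated)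
Conditions: Ac2O, DMAP, pyridine, rt → 40 °C; then H2O/THF
Reagents that add atoms: acetic anhydride, CC(=O)OC(C)=O
Why: DMAP-catalysed acetylation esterifies the hindered axial C3 hydroxyl, and the mixed anhydride formed in passing at C15 is hydrolysed back to the acid by the aqueous treatment.

Step 22
Reactants: 30 acetoxy acid silyl ether
Product: 31 (3S,4R,5S,9R,10S,13R)-3-acetoxy-19-hydroxylabd-7-en-15-oic acid (CNP0138726.1)
Conditions: Bu4NF, AcOH, THF, rt → 40 °C
Reagents that add atoms: none
Why: Fluoride-mediated desilylation frees the C19 alcohol under buffered conditions that spare the acetate, and acetyl migration is excluded because O3 and C19 are trans-diaxial.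

**Compound list**

1 | (S)-2-methylbutane-1,4-diol | OC[C@@H](C)CCO | starting material
2 | (S)-4-(tert-butyldimethylsilyloxy)-2-methylbutan-1-ol | OC[C@@H](C)CCO[Si](C)(C)C(C)(C)C | intermediate
3 | (S)-tert-butyl(4-iodo-3-methylbutoxy)dimethylsilane | IC[C@@H](C)CCO[Si](C)(C)C(C)(C)C | intermediate
4 | [(S)-4-(tert-butyldimethylsilyloxy)-2-methylbutyl]triphenylphosphonium iodide | CC(C)(C)[Si](C)(C)OCC[C@H](C)C[P+](c1ccccc1)(c1ccccc1)c1ccccc1.[I-] | intermediate
5 | 2-methylcyclohexane-1,3-dione | CC1C(=O)CCCC1=O | starting material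
6 | formaldehyde | C=O | starting material
7 | 2-(hydroxymethyl)-2-methylcyclohexane-1,3-dione | CC1(CO)C(=O)CCCC1=O | intermediate
8 | 2-[(tert-butyldiphenylsilyloxy)methyl]-2-methylcyclohexane-1,3-dione | CC1(CO[Si](c2ccccc2)(c2ccccc2)C(C)(C)C)C(=O)CCCC1=O | intermediate
9 | (2R,3R)-2-[(tert-butyldiphenylsilyloxy)methyl]-3-hydroxy-2-methylcyclohexan-1-one | O[C@@H]1CCCC(=O)[C@]1(C)CO[Si](c2ccccc2)(c2ccccc2)C(C)(C)C | intermediate
10 | (2R,3R)-3-(tert-butyldimethylsilyloxy)-2-[(tert-butyldiphenylsilyloxy)methyl]-2-methylcyclohexan-1-one | CC(C)(C)[Si](C)(C)O[C@@H]1CCCC(=O)[C@]1(C)CO[Si](c2ccccc2)(c2ccccc2)C(C)(C)C | intermediate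
11 | lithium enolate of 10 (C5=C10 enolate) | CC(C)(C)[Si](C)(C)O[C@@H]1CCC=C([O-])[C@]1(C)CO[Si](c2ccccc2)(c2ccccc2)C(C)(C)C.[Li+] | intermediate
12 | (2R,3R)-3-(tert-butyldimethylsilyloxy)-2-[(tert-butyldiphenylsilyloxy)methyl]-2,6-dimethylcyclohexan-1-one, both C6 epimers | CC(C)(C)[Si](C)(C)O[C@@H]1CCC(C)C(=O)[C@]1(C)CO[Si](c2ccccc2)(c2ccccc2)C(C)(C)C | intermediate
13 | potassium enolate of 12 (tetrasubstituted C5=C10 enolate) | CC(C)(C)[Si](C)(C)O[C@@H]1CCC(C)=C([O-])[C@]1(C)CO[Si](c2ccccc2)(c2ccccc2)C(C)(C)C.[K+] | intermediate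
14 | (5R,6R)-5-(tert-butyldimethylsilyloxy)-6-[(tert-butyldiphenylsilyloxy)methyl]-2,6-dimethylcyclohex-1-en-1-yl trifluoromethanesulfonate | CC(C)(C)[Si](C)(C)O[C@@H]1CCC(C)=C(OS(=O)(=O)C(F)(F)F)[C@]1(C)CO[Si](c2ccccc2)(c2ccccc2)C(C)(C)C | intermediate
15 | tert-butyl{[(1R,2R)-2-[(tert-butyldiphenylsilyloxy)methyl]-2,4-dimethyl-3-vinylcyclohex-3-en-1-yl]oxy}dimethylsilane | CC(C)(C)[Si](C)(C)O[C@@H]1CCC(C)=C(C=C)[C@]1(C)CO[Si](c2ccccc2)(c2ccccc2)C(C)(C)C | intermediate
16 | methyl but-2-ynoate | CC#CC(=O)OC | starting material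
17 | methyl 3α-(tert-butyldimethylsilyloxy)-19-(tert-butyldiphenylsilyloxy)-12,13,14,15,16-pentanorlabda-5,8-dien-11-oate (C20 α) | CC(C)(C)[Si](C)(C)O[C@@H]1CC[C@]2(C)C(=CCC(C)=C2C(=O)OC)[C@]1(C)CO[Si](c3ccccc3)(c3ccccc3)C(C)(C)C | intermediate
18 | methyl 3α-(tert-butyldimethylsilyloxy)-19-(tert-butyldiphenylsilyloxy)-12,13,14,15,16-pentanorlabd-8-en-11-oate (5β-H) | CC(C)(C)[Si](C)(C)O[C@@H]1CC[C@]2(C)[C@H](CCC(C)=C2C(=O)OC)[C@]1(C)CO[Si](c3ccccc3)(c3ccccc3)C(C)(C)C | intermediate
19 | 3α-(tert-butyldimethylsilyloxy)-19-(tert-butyldiphenylsilyloxy)-12,13,14,15,16-pentanorlabd-8-en-11-ol | CC(C)(C)[Si](C)(C)O[C@@H]1CC[C@]2(C)[C@H](CCC(C)=C2CO)[C@]1(C)CO[Si](c3ccccc3)(c3ccccc3)C(C)(C)C | intermediate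
20 | 3α-(tert-butyldimethylsilyloxy)-19-(tert-butyldiphenylsilyloxy)-12,13,14,15,16-pentanorlabd-8-en-11-al | CC(C)(C)[Si](C)(C)O[C@@H]1CC[C@]2(C)[C@H](CCC(C)=C2C=O)[C@]1(C)CO[Si](c3ccccc3)(c3ccccc3)C(C)(C)C | intermediate
21 | potassium 3α-(tert-butyldimethylsilyloxy)-19-(tert-butyldiphenylsilyloxy)-12,13,14,15,16-pentanorlabda-7,9(11)-dien-11-olate (enolate geometry not defined) | CC(C)(C)[Si](C)(C)O[C@@H]1CC[C@]2(C)[C@H](CC=C(C)C2=C[O-])[C@]1(C)CO[Si](c3ccccc3)(c3ccccc3)C(C)(C)C.[K+] | intermediate
22 | 3α-(tert-butyldimethylsilyloxy)-19-(tert-butyldiphenylsilyloxy)-12,13,14,15,16-pentanorlabd-7-en-11-al (9β-H) | CC(C)(C)[Si](C)(C)O[C@@H]1CC[C@]2(C)[C@H](CC=C(C)[C@H]2C=O)[C@]1(C)CO[Si](c3ccccc3)(c3ccccc3)C(C)(C)C | intermediate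
23 | [(S)-4-(tert-butyldimethylsilyloxy)-2-methylbutylidene]triphenylphosphorane | CC(C)(C)[Si](C)(C)OCC[C@H](C)C=P(c1ccccc1)(c1ccccc1)c1ccccc1 | intermediate
24 | (11Z,13S)-3α,15-bis(tert-butyldimethylsilyloxy)-19-(tert-butyldiphenylsilyloxy)labda-7,11-diene | CC(C)(C)[Si](C)(C)O[C@@H]1CC[C@]2(C)[C@H](CC=C(C)[C@H]2/C=C\[C@@H](C)CCO[Si](C)(C)C(C)(C)C)[C@]1(C)CO[Si](c3ccccc3)(c3ccccc3)C(C)(C)C | intermediate
25 | (13R)-3α,15-bis(tert-butyldimethylsilyloxy)-19-(tert-butyldiphenylsilyloxy)labd-7-ene | CC(C)(C)[Si](C)(C)O[C@@H]1CC[C@]2(C)[C@H](CC=C(C)[C@H]2CC[C@@H](C)CCO[Si](C)(C)C(C)(C)C)[C@]1(C)CO[Si](c3ccccc3)(c3ccccc3)C(C)(C)C | intermediate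
26 | (13R)-19-(tert-butyldiphenylsilyloxy)labd-7-ene-3α,15-diol | O[C@@H]1CC[C@]2(C)[C@H](CC=C(C)[C@H]2CC[C@@H](C)CCO)[C@]1(C)CO[Si](c3ccccc3)(c3ccccc3)C(C)(C)C | intermediate
27 | (13R)-19-(tert-butyldiphenylsilyloxy)-3-oxolabd-7-en-15-oic acid | O=C1CC[C@]2(C)[C@H](CC=C(C)[C@H]2CC[C@@H](C)CC(=O)O)[C@]1(C)CO[Si](c3ccccc3)(c3ccccc3)C(C)(C)C | intermediate
28 | (13R)-19-(tert-butyldiphenylsilyloxy)-3β-hydroxylabd-7-en-15-oic acid | O[C@H]1CC[C@]2(C)[C@H](CC=C(C)[C@H]2CC[C@@H](C)CC(=O)O)[C@]1(C)CO[Si](c3ccccc3)(c3ccccc3)C(C)(C)C | intermediate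
29 | acetic (13R)-3β-acetoxy-19-(tert-butyldiphenylsilyloxy)labd-7-en-15-oic anhydride | CC(=O)O[C@H]1CC[C@]2(C)[C@H](CC=C(C)[C@H]2CC[C@@H](C)CC(=O)OC(C)=O)[C@]1(C)CO[Si](c3ccccc3)(c3ccccc3)C(C)(C)C | intermediate
30 | (13R)-3β-acetoxy-19-(tert-butyldiphenylsilyloxy)labd-7-en-15-oic acid | CC(=O)O[C@H]1CC[C@]2(C)[C@H](CC=C(C)[C@H]2CC[C@@H](C)CC(=O)O)[C@]1(C)CO[Si](c3ccccc3)(c3ccccc3)C(C)(C)C | intermediate
31 | (3S,4R,5S,9R,10S,13R)-3-acetoxy-19-hydroxylabd-7-en-15-oic acid (3β-OAc, C19 and C20 α, H-5 and H-9 β) | CC(=O)O[C@H]1CC[C@]2(C)[C@H](CC=C(C)[C@H]2CC[C@@H](C)CC(=O)O)[C@]1(C)CO | target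

**Totals and risks**

Total step count: 22. Longest linear sequence: 19 steps (steps 4 to 22, from 2-methylcyclohexane-1,3-dione 5 to target 31); steps 1 to 3 make the side-chain fragment 4.

Steps most likely to fail:

1. Step 11 (Diels–Alder reaction). The cycloaddition may be slow at the tetrasubstituted diene terminus with the weakly activated ynoate, so that the diene is eroded by the Lewis acid, or the two diene faces may be discriminated too weakly. Fallback: setting out from diene 15, the more electrophilic but-2-ynal is used with Me2AlCl in CH2Cl2 at −78 °C, where face discrimination should be sharper, to give the dienal F1. Hydrogenation of its C5=C6 bond (H2, Pd/C, EtOAc) then leads to enal 20, where the route is rejoined without steps 13 and 14.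

2. Step 15 (deconjugation). The base may remove a proton from the C17 methyl group instead of C7, which would give the exocyclic alkene, or the product may drift back into conjugation during protonation and work-up. Fallback: setting out from enal 20, acid-catalysed enol acetylation (isopropenyl acetate, TsOH cat., 60 °C) fixes the thermodynamic endocyclic regiochemistry in the isolable dienol acetate F2. Deconjugative reduction of F2 with NaBH4 in EtOH/H2O at 0 °C, in which C9 is protonated from the β face and the aldehyde is reduced before it can reconjugate, gives the homoallylic alcohol F3. Dess–Martin oxidation of F3 returns to aldehyde 22.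

3. Step 16 (Wittig olefination). The ylide may act as a base on the α-branched, allylically activated aldehyde, causing reconjugation or C9 epimerisation instead of addition. Fallback: setting out from iodide 3 and aldehyde 22, iodine–lithium exchange (t-BuLi, Et2O, −78 °C) gives the alkyllithium F4, which is transmetalated with CeCl3 in THF to the weakly basic alkylcerium dichloride F5. Addition of F5 to 22 forms the C11–C12 bond in the C11 carbinol F6 (both C11 epimers). Conversion to the xanthate F7 (NaH, CS2, MeI) and Barton–McCombie deoxygenation (Bu3SnH in high concentration, AIBN, toluene, 80 °C) give 25, where the route is rejoined without step 17.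

**Further compounds**

F1 | step 11 | 3α-(tert-butyldimethylsilyloxy)-19-(tert-butyldiphenylsilyloxy)-12,13,14,15,16-pentanorlabda-5,8-dien-11-al | CC(C)(C)[Si](C)(C)O[C@@H]1CC[C@]2(C)C(=CCC(C)=C2C=O)[C@]1(C)CO[Si](c3ccccc3)(c3ccccc3)C(C)(C)C
F2 | step 15 | 3α-(tert-butyldimethylsilyloxy)-19-(tert-butyldiphenylsilyloxy)-12,13,14,15,16-pentanorlabda-7,9(11)-dien-11-yl acetate | CC(C)(C)[Si](C)(C)O[C@@H]1CC[C@]2(C)[C@H](CC=C(C)C2=COC(C)=O)[C@]1(C)CO[Si](c3ccccc3)(c3ccccc3)C(C)(C)C
F3 | step 15 | 3α-(tert-butyldimethylsilyloxy)-19-(tert-butyldiphenylsilyloxy)-12,13,14,15,16-pentanorlabd-7-en-11-ol (9β-H) | CC(C)(C)[Si](C)(C)O[C@@H]1CC[C@]2(C)[C@H](CC=C(C)[C@H]2CO)[C@]1(C)CO[Si](c3ccccc3)(c3ccccc3)C(C)(C)C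
F4 | step 16 | [(R)-4-(tert-butyldimethylsilyloxy)-2-methylbutyl]lithium | [Li]C[C@@H](C)CCO[Si](C)(C)C(C)(C)C
F5 | step 16 | [(S)-4-(tert-butyldimethylsilyloxy)-2-methylbutyl]cerium dichloride | Cl[Ce](Cl)C[C@@H](C)CCO[Si](C)(C)C(C)(C)C
F6 | step 16 | 3α,15-bis(tert-butyldimethylsilyloxy)-19-(tert-butyldiphenylsilyloxy)labd-7-en-11-ol (both C11 epimers, C13 as in 25) | CC(C)(C)[Si](C)(C)O[C@@H]1CC[C@]2(C)[C@H](CC=C(C)[C@H]2C(O)C[C@@H](C)CCO[Si](C)(C)C(C)(C)C)[C@]1(C)CO[Si](c3ccccc3)(c3ccccc3)C(C)(C)C
F7 | step 16 | O-[3α,15-bis(tert-butyldimethylsilyloxy)-19-(tert-butyldiphenylsilyloxy)labd-7-en-11-yl] S-methyl dithiocarbonate | CC(C)(C)[Si](C)(C)O[C@@H]1CC[C@]2(C)[C@H](CC=C(C)[C@H]2C(OC(=S)SC)C[C@@H](C)CCO[Si](C)(C)C(C)(C)C)[C@]1(C)CO[Si](c3ccccc3)(c3ccccc3)C(C)(C)C
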